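## Retrosynthetic overview

Lignan numbering is used: guaiacyl chain C7–C9, syringyl chain C7'–C9'.

1. The strategy rests on the tetrahydrofuran ring C7–O–C9'–C8'–C8, which carries the one-carbon branch C7' on C8' and the carboxyl carbon C9 on C8. C8, C8', C9' and C7' are the four carbons of an ester-substituted trimethylenemethane (TMM), and C7 with the ring oxygen is the carbonyl group of O-benzylvanillin. Cutting C7–C8 and O–C9' gives a palladium-catalysed asymmetric (3+2) cycloaddition.
2. The γ-lactone ring C8–C9(=O)–O–C7'–C8' is cut at O–C7' and at the aryl–C7' bond. The syringyl ring is put on the exocyclic methylene carbon C7' by Heck arylation, and the C9 acid then adds across the C7'=C8' styrene bond.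
3. The dipole precursor is methyl 2-acetoxy-3-[(trimethylsilyl)methyl]but-3-enoate, two steps from (2-bromoallyl)trimethylsilane and methyl glyoxylate. With the acetate on the ester-bearing carbon and silicon on the free methylene, ionisation and desilylation give the same ester-stabilised Pd–TMM as an α-silyl ester would. This layout avoids the lability of an α-silyl ester and the α/γ regiochemistry problem of carboxylating a silylallyl anion.
4. Ring order: tetrahydrofuran first (C7 from the chiral ligand, C8 trans to it), lactone second (C8' and C7' fixed by cis ring fusion and the exo position of the aryl group). Both phenols stay benzylated until the last step.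

Key step: step 3

Assumption: the ligand PA is the phosphoramidite from BINOL and trans-2,5-di(naphthalen-2-yl)pyrrolidine; because the sense of induction with an ester-substituted dipole cannot be predicted safely, the antipode that gives (S) at C7 is picked in a scouting run on 6, and the route is written for it.

## Route

Step 1
Reactants: 1 (2-bromoallyl)trimethylsilane; 2 methyl glyoxylate (freshly distilled)
Product: 4 methyl 2-hydroxy-3-[(trimethylsilyl)methyl]but-3-enoate (racemic), via vinylmagnesium reagent 3 (not isolated)
Conditions: Mg, THF, 40 °C; then 2, THF, −78 °C; aq. NH4Cl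
Reagents that add atoms: none
Why: Magnesium inserts into the vinylic C–Br bond and the alkenyl Grignard reagent adds to the aldehyde carbonyl of methyl glyoxylate, which at −78 °C is far more electrophilic than the ester (Grignard addition); the carbinol centre is left racemic because it is destroyed on ionisation in step 3.

Step 2
Reactants: 4 methyl 2-hydroxy-3-[(trimethylsilyl)methyl]but-3-enoate
Product: 5 methyl 2-acetoxy-3-[(trimethylsilyl)methyl]but-3-enoate (racemic)
Conditions: Ac2O, pyridine, DMAP (cat.), CH2Cl2, 0 °C to rt
Reagents that add atoms: acetic anhydride, CC(=O)OC(C)=O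
Why: DMAP-catalysed acetylation of the secondary alcohol installs the leaving group for zerovalent palladium, and the allylsilane is inert to these mildly basic conditions.

Step 3
Reactants: 5 methyl 2-acetoxy-3-[(trimethylsilyl)methyl]but-3-enoate; 6 O-benzylvanillin
Product: 7 methyl (2S,3S)-2-[4-(benzyloxy)-3-methoxyphenyl]-4-methylidenetetrahydrofuran-3-carboxylate (2,3-trans)
Conditions: Pd(dba)2 (5 mol %), phosphoramidite PA (10 mol %), In(acac)3 (10 mol %), toluene, 25–45 °C
Reagents that add atoms: none
Why: Zerovalent palladium ionises the allylic acetate of 5, the liberated acetate removes the trimethylsilyl group from the remote methylene, and the resulting Pd–TMM zwitterion carries its negative charge on the ester-bearing carbon (an ester enolate flanked by a symmetrical π-allyl unit). That carbon adds to the aldehyde carbonyl of 6, activated by In(acac)3, to form C7–C8, and the alkoxide closes the tetrahydrofuran by attacking the π-allyl terminus C9' (O–C9'; intramolecular allylic etherification, 5-exo with respect to the departing palladium), which leaves C7' as the exocyclic methylene. The closest known reaction type is the palladium-catalysed asymmetric TMM (3+2) cycloaddition of aryl aldehydes with phosphoramidite ligands, together with cycloadditions of acceptor-substituted (cyano) donors of the same acetoxy/silylmethyl layout, which bond through the substituted carbon. C7 is set by the chiral phosphoramidite on palladium, which differentiates the aldehyde faces in C–C bond formation and ring closure; C8 is set relative to C7 by the preference for the 2,3-trans product, which is also the thermodynamic isomer because C8–H is enolisable. The step needs bonding through the ester carbon and not the unsubstituted terminus, secured by the ester stabilising the carbanion, and ring closure in preference to O-silylation of the intermediate alkoxide, which the indium co-catalyst secures.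

Step 4
Reactants: 8 2,6-dimethoxyphenol
Product: 9 4-iodo-2,6-dimethoxyphenol
Conditions: NIS, MeCN, 0 °C, dark
Reagents that add atoms: N-iodosuccinimide, O=C1CCC(=O)N1I
Why: Electrophilic aromatic iodination directed para by the free phenol, both ortho positions being blocked by methoxy groups.

Step 5
Reactants: 9 4-iodo-2,6-dimethoxyphenol
Product: 10 2-(benzyloxy)-5-iodo-1,3-dimethoxybenzene
Conditions: BnBr, K2CO3, DMF, 50 °C
Reagents that add atoms: benzyl bromide, BrCc1ccccc1
Why: Williamson etherification of the phenoxide with benzyl bromide, which proceeds despite the two flanking methoxy groups in a dipolar aprotic solvent.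

Step 6
Reactants: 7 methyl (2S,3S)-2-[4-(benzyloxy)-3-methoxyphenyl]-4-methylidenetetrahydrofuran-3-carboxylate; 10 2-(benzyloxy)-5-iodo-1,3-dimethoxybenzene
Product: 11 methyl (2S,3S,4Z)-2-[4-(benzyloxy)-3-methoxyphenyl]-4-{[4-(benzyloxy)-3,5-dimethoxyphenyl]methylidene}tetrahydrofuran-3-carboxylate
Conditions: Pd(OAc)2 (10 mol %), Bu4NCl, NaHCO3, DMF, 70 °C
Reagents that add atoms: none
Why: Mizoroki–Heck arylation under ligand-free phase-transfer conditions: the arylpalladium iodide adds across the 1,1-disubstituted alkene with aryl on the unsubstituted carbon C7', and β-hydride elimination from the freely rotating benzylic CH2 should give the aryl-conjugated trisubstituted alkene (Z expected, either geometry is usable because step 8 erases it), with C7 and C8 untouched.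

Step 7
Reactants: 11 methyl (2S,3S,4Z)-2-[4-(benzyloxy)-3-methoxyphenyl]-4-{[4-(benzyloxy)-3,5-dimethoxyphenyl]methylidene}tetrahydrofuran-3-carboxylate
Product: 12 (2S,3S,4Z)-2-[4-(benzyloxy)-3-methoxyphenyl]-4-{[4-(benzyloxy)-3,5-dimethoxyphenyl]methylidene}tetrahydrofuran-3-carboxylic acid
Conditions: LiOH, THF/H2O, 0 °C; then 1 M HCl, 0 °C
Reagents that add atoms: lithium hydroxide, [Li+].[OH-]
Why: Saponification of the methyl ester; C8 already has the more stable 2,3-trans configuration, and the cold, short reaction limits deprotonation at C8 that could move the double bond into conjugation with the carboxyl group.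

Step 8
Reactants: 12 (2S,3S,4Z)-2-[4-(benzyloxy)-3-methoxyphenyl]-4-{[4-(benzyloxy)-3,5-dimethoxyphenyl]methylidene}tetrahydrofuran-3-carboxylic acid
Product: 13 (3S,3aR,6S,6aS)-6-[4-(benzyloxy)-3-methoxyphenyl]-3-[4-(benzyloxy)-3,5-dimethoxyphenyl]tetrahydro-1H,3H-furo[3,4-c]furan-1-one
Conditions: TfOH (10 mol %), CH2Cl2, −20 to 0 °C
Reagents that add atoms: none
Why: Acid-catalysed intramolecular hydroacyloxylation of an electron-rich styrene: reversible protonation at C8' gives the para-alkoxybenzylic cation at C7', which only the isomer with the C7' branch cis to the carboxyl group can capture (a trans-fused five–five lactone is too strained), so C8' ends with its hydrogen cis to H8, while the aryl group at C7' settles on the exo (convex) face because the benzylic C–O bond forms reversibly; the closure is formally 5-endo but runs through a free cation.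

Step 9
Reactants: 13 (3S,3aR,6S,6aS)-6-[4-(benzyloxy)-3-methoxyphenyl]-3-[4-(benzyloxy)-3,5-dimethoxyphenyl]tetrahydro-1H,3H-furo[3,4-c]furan-1-one
Product: 14 (3S,3aR,6S,6aS)-6-(4-hydroxy-3-methoxyphenyl)-3-(4-hydroxy-3,5-dimethoxyphenyl)tetrahydro-1H,3H-furo[3,4-c]furan-1-one (CNP0142585.1)
Conditions: H2 (1 atm), palladium on carbon (10 % Pd), EtOAc, rt, monitored
Reagents that add atoms: none
Why: Hydrogenolysis of the two aryl benzyl ethers; under neutral conditions in an aprotic solvent at ambient pressure the O-benzyl groups should cleave well before the hindered secondary benzylic C7–O and C7'–O bonds of the bicycle, and no stereocentre is touched.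

## Compound list

1 | (2-bromoallyl)trimethylsilane | C[Si](C)(C)CC(Br)=C | starting material
2 | methyl glyoxylate | COC(=O)C=O | starting material
3 | [3-(trimethylsilyl)prop-1-en-2-yl]magnesium bromide | C[Si](C)(C)CC(=C)[Mg]Br | intermediate (not isolated)
4 | methyl 2-hydroxy-3-[(trimethylsilyl)methyl]but-3-enoate (racemic) | COC(=O)C(O)C(=C)C[Si](C)(C)C | intermediate
5 | methyl 2-acetoxy-3-[(trimethylsilyl)methyl]but-3-enoate (racemic) | COC(=O)C(OC(C)=O)C(=C)C[Si](C)(C)C | intermediate
6 | O-benzylvanillin, 4-(benzyloxy)-3-methoxybenzaldehyde | COc1cc(C=O)ccc1OCc1ccccc1 | starting material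
7 | methyl (2S,3S)-2-[4-(benzyloxy)-3-methoxyphenyl]-4-methylidenetetrahydrofuran-3-carboxylate | COc1cc([C@H]2OCC(=C)[C@@H]2C(=O)OC)ccc1OCc1ccccc1 | intermediate
8 | 2,6-dimethoxyphenol | COc1cccc(OC)c1O | starting material
9 | 4-iodo-2,6-dimethoxyphenol | COc1cc(I)cc(OC)c1O | intermediate
10 | 2-(benzyloxy)-5-iodo-1,3-dimethoxybenzene | COc1cc(I)cc(OC)c1OCc1ccccc1 | intermediate
11 | methyl (2S,3S,4Z)-2-[4-(benzyloxy)-3-methoxyphenyl]-4-{[4-(benzyloxy)-3,5-dimethoxyphenyl]methylidene}tetrahydrofuran-3-carboxylate | COc1cc([C@H]2OC/C(=C\c3cc(OC)c(OCc4ccccc4)c(OC)c3)[C@@H]2C(=O)OC)ccc1OCc1ccccc1 | intermediate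
12 | (2S,3S,4Z)-2-[4-(benzyloxy)-3-methoxyphenyl]-4-{[4-(benzyloxy)-3,5-dimethoxyphenyl]methylidene}tetrahydrofuran-3-carboxylic acid | COc1cc([C@H]2OC/C(=C\c3cc(OC)c(OCc4ccccc4)c(OC)c3)[C@@H]2C(=O)O)ccc1OCc1ccccc1 | intermediate
13 | (3S,3aR,6S,6aS)-6-[4-(benzyloxy)-3-methoxyphenyl]-3-[4-(benzyloxy)-3,5-dimethoxyphenyl]tetrahydro-1H,3H-furo[3,4-c]furan-1-one | COc1cc([C@H]2OC[C@H]3[C@@H]2C(=O)O[C@@H]3c2cc(OC)c(OCc4ccccc4)c(OC)c2)ccc1OCc1ccccc1 | intermediate
14 | (3S,3aR,6S,6aS)-6-(4-hydroxy-3-methoxyphenyl)-3-(4-hydroxy-3,5-dimethoxyphenyl)tetrahydro-1H,3H-furo[3,4-c]furan-1-one | COc1cc([C@H]2OC[C@H]3[C@@H]2C(=O)O[C@@H]3c2cc(OC)c(O)c(OC)c2)ccc1O | target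

## Step count and risks

Total step count: 9. Longest linear sequence: 7 steps (steps 1, 2, 3, 6, 7, 8, 9).

Steps most likely to fail:

1. Step 3. The ester-stabilised dipole is a weaker nucleophile than the parent TMM and the aldehyde is electron-rich, so the aldol-type addition may be slow or reversible. That would allow protonation of the dipole, erosion of the facial selectivity at C7, or base-induced migration of the exocyclic double bond into conjugation with the ester. The fallback sets out from 6 and returns at 7.
   - Vinylmagnesium bromide adds to 6 to give racemic 1-[4-(benzyloxy)-3-methoxyphenyl]prop-2-en-1-ol F1.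
   - Katsuki–Sharpless kinetic resolution (Ti(OiPr)4, D-(−)-diisopropyl tartrate, t-BuOOH, 4 Å sieves, CH2Cl2, −20 °C) epoxidises the (S)-alcohol as the fast enantiomer by the usual facial rule, giving the erythro epoxy alcohol (R)-[4-(benzyloxy)-3-methoxyphenyl][(2S)-oxiran-2-yl]methanol F2.
   - O-Propargylation (NaH, propargyl bromide, THF) gives (2S)-2-{(R)-[4-(benzyloxy)-3-methoxyphenyl](prop-2-yn-1-yloxy)methyl}oxirane F3.
   - Cp2TiCl (from Cp2TiCl2 and zinc dust, THF) opens the epoxide reductively to the C8 radical, which cyclises 5-exo-dig onto the alkyne trans to the aryl group and gives [(2S,3R)-2-[4-(benzyloxy)-3-methoxyphenyl]-4-methylidenetetrahydrofuran-3-yl]methanol F4. The epoxide stereocentre is erased in this step, so only the carbinol configuration is carried over.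
   - Oxidation (TEMPO, PhI(OAc)2, aqueous MeCN) gives (2S,3S)-2-[4-(benzyloxy)-3-methoxyphenyl]-4-methylidenetetrahydrofuran-3-carboxylic acid F5, and Me3SiCHN2 in MeOH/toluene gives 7.

2. Step 6. After carbopalladation the tertiary alkylpalladium at C8' may lose a ring hydride (from C8 or C9') instead of a benzylic one, or the base may conjugate the alkene before arylation. Either path gives endocyclic alkene isomers that cannot lactonise. The fallback sets out from 7 and returns at 11.
   - Cross-metathesis of 7 with vinylboronic acid pinacol ester (second-generation Hoveyda–Grubbs catalyst, CH2Cl2, 40 °C) gives methyl (2S,3S,4Z)-2-[4-(benzyloxy)-3-methoxyphenyl]-4-[(4,4,5,5-tetramethyl-1,3,2-dioxaborolan-2-yl)methylidene]tetrahydrofuran-3-carboxylate F6.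
   - Suzuki–Miyaura coupling of F6 with 10 (Pd(dppf)Cl2, K3PO4, aqueous dioxane, 60 °C) gives 11 with the alkene position fixed.

3. Step 8. The acid may also ionise the benzylic C7–O bond of the tetrahydrofuran, which would epimerise C7 or lead to Friedel–Crafts closure onto an aryl ring before the lactone is secured. The fallback sets out from 11 and returns at 13, so step 7 is then not needed.
   - Mukaiyama-type Markovnikov hydration of 11 (Mn(dpm)3, PhSiH3, O2, i-PrOH/CH2Cl2, then PPh3) delivers hydrogen to C8' from the face opposite the ester and oxygen to benzylic C7'. It gives methyl (7S,8S,8'R,7'S)-2-[4-(benzyloxy)-3-methoxyphenyl]-4-{[4-(benzyloxy)-3,5-dimethoxyphenyl](hydroxy)methyl}tetrahydrofuran-3-carboxylate F7 (2,3-trans, 3,4-cis, lignan-numbered descriptors).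
   - F7 lactonises onto the cis ester with catalytic PPTS in toluene to give 13. The same mild acid should equilibrate any C7' epimer to the exo-aryl lactone.

## Further compounds

F1 | step 3 | rac-1-[4-(benzyloxy)-3-methoxyphenyl]prop-2-en-1-ol | COc1cc(C(O)C=C)ccc1OCc1ccccc1
F2 | step 3 | (R)-[4-(benzyloxy)-3-methoxyphenyl][(2S)-oxiran-2-yl]methanol | COc1cc([C@H]([C@@H]2CO2)O)ccc1OCc1ccccc1
F3 | step 3 | (2S)-2-{(R)-[4-(benzyloxy)-3-methoxyphenyl](prop-2-yn-1-yloxy)methyl}oxirane | COc1cc([C@H]([C@@H]2CO2)OCC#C)ccc1OCc1ccccc1
F4 | step 3 | [(2S,3R)-2-[4-(benzyloxy)-3-methoxyphenyl]-4-methylidenetetrahydrofuran-3-yl]methanol | COc1cc([C@H]2OCC(=C)[C@@H]2CO)ccc1OCc1ccccc1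
F5 | step 3 | (2S,3S)-2-[4-(benzyloxy)-3-methoxyphenyl]-4-methylidenetetrahydrofuran-3-carboxylic acid | COc1cc([C@H]2OCC(=C)[C@@H]2C(=O)O)ccc1OCc1ccccc1
F6 | step 6 | methyl (2S,3S,4Z)-2-[4-(benzyloxy)-3-methoxyphenyl]-4-[(4,4,5,5-tetramethyl-1,3,2-dioxaborolan-2-yl)methylidene]tetrahydrofuran-3-carboxylate | COc1cc([C@H]2OC/C(=C\B3OC(C)(C)C(C)(C)O3)[C@@H]2C(=O)OC)ccc1OCc1ccccc1
F7 | step 8 | methyl (7S,8S,8'R,7'S)-2-[4-(benzyloxy)-3-methoxyphenyl]-4-{[4-(benzyloxy)-3,5-dimethoxyphenyl](hydroxy)methyl}tetrahydrofuran-3-carboxylate | COc1cc([C@H]2OC[C@H]([C@H](O)c3cc(OC)c(OCc4ccccc4)c(OC)c3)[C@@H]2C(=O)OC)ccc1OCc1ccccc1
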